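**Assumption:** the target has no stereocentre, so the "single enantiomer" is the achiral compound itself; the racemic intermediates 14, 17 and 19 lose their stereocentres again. Phenoxide, alkoxide and enolate salts of numbered compounds are not numbered separately.

**Retrosynthetic overview**
1. Target ⇐ 8-O-acylation of an 8-hydroxy-5,7-di-O-benzyl flavone, then hydrogenolysis; the 8-oxygen is carried as a MOM ether, the 5- and 7-oxygens as benzyl ethers.
2. Pyranone ring (formed last) ⇐ oxidative cyclisation of a 2'-hydroxychalcone to the flavonol, then 3-O-methylation.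
3. Chalcone ⇐ intermolecular Claisen–Schmidt aldol condensation of the fully oxygenated acetophenone 15 with 4-methoxybenzaldehyde 16 (key C–C bond, flavone C2–C3).
4. Acetophenone 15 ⇐ three formylations on 2-methoxyresorcinol dibenzyl ether: two formyl groups are turned into oxygen (Baeyer–Villiger) and the last into the acetyl group; the A ring comes from the starting material.

**Route**

Step 1
Reactants: 1 2-methoxybenzene-1,3-diol (2-methoxyresorcinol)
Product: 2 1,3-bis(benzyloxy)-2-methoxybenzene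
Conditions: BnBr (2.3 equiv), K2CO3, DMF, 60 °C
Reagents that add atoms: benzyl bromide BrCc1ccccc1
Why: Williamson ether synthesis on both equivalent phenols puts in the groups that later become the free 5- and 7-OH.

Step 2
Reactants: 2 1,3-bis(benzyloxy)-2-methoxybenzene
Product: 4 2,4-bis(benzyloxy)-3-methoxybenzaldehyde, via aryl iminium salt 3 (not isolated)
Conditions: POCl3, DMF, 0 → 80 °C; then H2O
Reagents that add atoms: N,N-dimethylformamide CN(C)C=O; water O
Why: Vilsmeier–Haack formylation goes to C4, which is ortho to one benzyloxy group and para to the other, as in the formylation of 1,2,3-trimethoxybenzene.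

Step 3
Reactants: 4 2,4-bis(benzyloxy)-3-methoxybenzaldehyde
Product: 6 2,4-bis(benzyloxy)-3-methoxyphenol, via aryl formate 5 (not isolated)
Conditions: mCPBA, CH2Cl2, rt; then K2CO3 (cat.), MeOH
Reagents that add atoms: mCPBA OOC(=O)c1cccc(Cl)c1
Why: Baeyer–Villiger (Dakin-type) oxidation of an ortho/para-alkoxy benzaldehyde migrates the electron-rich aryl group to give the formate, which methanolysis cleaves to the phenol.

Step 4
Reactants: 6 2,4-bis(benzyloxy)-3-methoxyphenol
Product: 8 3,5-bis(benzyloxy)-2-hydroxy-4-methoxybenzaldehyde, via salicyl alcohol 7 (not isolated)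
Conditions: MgCl2 (anhydrous), Et3N, (CH2O)n, MeCN, reflux; dilute HCl work-up
Reagents that add atoms: paraformaldehyde (reacts as formaldehyde) C=O
Why: Magnesium-mediated ortho-formylation (Casnati–Skattebøl) delivers formaldehyde only to the one free position ortho to the phenoxide, and the hydroxymethyl intermediate is oxidised by a second formaldehyde.

Step 5
Reactants: 8 3,5-bis(benzyloxy)-2-hydroxy-4-methoxybenzaldehyde
Product: 9 3,5-bis(benzyloxy)-4-methoxy-2-(methoxymethoxy)benzaldehyde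
Conditions: NaH, MOMCl, DMF, 0 °C → rt
Reagents that add atoms: chloromethyl methyl ether COCCl
Why: O-alkylation of the sodium phenoxide fixes the future 8-oxygen as a MOM acetal, which is base-stable and orthogonal to benzyl.

Step 6
Reactants: 9 3,5-bis(benzyloxy)-4-methoxy-2-(methoxymethoxy)benzaldehyde
Product: 11 3,5-bis(benzyloxy)-4-methoxy-2-(methoxymethoxy)phenol, via aryl formate 10 (not isolated)
Conditions: mCPBA, CH2Cl2, 0 °C → rt; then K2CO3 (cat.), MeOH, N2
Reagents that add atoms: mCPBA OOC(=O)c1cccc(Cl)c1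
Why: A second Baeyer–Villiger oxidation and formate methanolysis turn the formyl carbon into the phenol oxygen that will become O1 of the flavone.

Step 7
Reactants: 11 3,5-bis(benzyloxy)-4-methoxy-2-(methoxymethoxy)phenol
Product: 13 4,6-bis(benzyloxy)-2-hydroxy-5-methoxy-3-(methoxymethoxy)benzaldehyde, via salicyl alcohol 12 (not isolated)
Conditions: MgCl2 (anhydrous), Et3N, (CH2O)n, MeCN, reflux; aq. NH4Cl work-up
Reagents that add atoms: paraformaldehyde (reacts as formaldehyde) C=O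
Why: The same magnesium-mediated ortho-formylation can only occur at the last free ring position, and it avoids the Lewis acids that would cleave MOM or benzyl ethers.

Step 8
Reactants: 13 4,6-bis(benzyloxy)-2-hydroxy-5-methoxy-3-(methoxymethoxy)benzaldehyde
Product: 14 racemic 1-[4,6-bis(benzyloxy)-2-hydroxy-5-methoxy-3-(methoxymethoxy)phenyl]ethan-1-ol
Conditions: MeMgBr (3 equiv), THF, 0 °C → rt; aq. NH4Cl; used crude
Reagents that add atoms: methylmagnesium bromide C[Mg]Br
Why: Grignard addition to the aldehyde (the first equivalent deprotonates the phenol) gives the carbinol, whose new stereocentre is formed racemic and is erased in step 9.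

Step 9
Reactants: 14 racemic 1-[4,6-bis(benzyloxy)-2-hydroxy-5-methoxy-3-(methoxymethoxy)phenyl]ethan-1-ol
Product: 15 1-[4,6-bis(benzyloxy)-2-hydroxy-5-methoxy-3-(methoxymethoxy)phenyl]ethan-1-one
Conditions: activated MnO2 (excess), CH2Cl2, rt
Reagents that add atoms: none
Why: Benzylic alcohol oxidation with MnO2 gives the chelated o-hydroxyacetophenone, and the fully substituted ring leaves no position open for phenol coupling.

Step 10
Reactants: 15 1-[4,6-bis(benzyloxy)-2-hydroxy-5-methoxy-3-(methoxymethoxy)phenyl]ethan-1-one; 16 4-methoxybenzaldehyde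
Product: 18 (E)-1-[4,6-bis(benzyloxy)-2-hydroxy-5-methoxy-3-(methoxymethoxy)phenyl]-3-(4-methoxyphenyl)prop-2-en-1-one, via aldol adduct 17 (not isolated)
Conditions: KOH (50 % aq.), EtOH, rt, 48 h; then cold dilute AcOH
Reagents that add atoms: none
Why: Claisen–Schmidt crossed aldol condensation of the acetophenone enolate with the non-enolisable aldehyde, followed by E1cB dehydration, gives the thermodynamically favoured E-enone.

Step 11
Reactants: 18 (E)-1-[4,6-bis(benzyloxy)-2-hydroxy-5-methoxy-3-(methoxymethoxy)phenyl]-3-(4-methoxyphenyl)prop-2-en-1-one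
Product: 20 5,7-bis(benzyloxy)-3-hydroxy-6-methoxy-8-(methoxymethoxy)-2-(4-methoxyphenyl)-4H-chromen-4-one, via trans-3-hydroxyflavanone 19 (not isolated)
Conditions: 30 % H2O2, 2 M NaOH, MeOH/THF, 0 °C → rt; then dilute HCl to pH 4
Reagents that add atoms: hydrogen peroxide OO
Why: Algar–Flynn–Oyamada reaction, in which the phenoxide closes onto the β-carbon, the enolate is hydroxylated and the dihydroflavonol is oxidised on to the flavonol, helped by the donating 4-methoxy group on the B ring.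

Step 12
Reactants: 20 5,7-bis(benzyloxy)-3-hydroxy-6-methoxy-8-(methoxymethoxy)-2-(4-methoxyphenyl)-4H-chromen-4-one
Product: 21 5,7-bis(benzyloxy)-3,6-dimethoxy-8-(methoxymethoxy)-2-(4-methoxyphenyl)-4H-chromen-4-one
Conditions: MeI, K2CO3, acetone, reflux
Reagents that add atoms: iodomethane CI
Why: O-methylation (Williamson) of the only free hydroxyl installs the 3-methoxy group.

Step 13
Reactants: 21 5,7-bis(benzyloxy)-3,6-dimethoxy-8-(methoxymethoxy)-2-(4-methoxyphenyl)-4H-chromen-4-one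
Product: 22 5,7-bis(benzyloxy)-8-hydroxy-3,6-dimethoxy-2-(4-methoxyphenyl)-4H-chromen-4-one
Conditions: 2 M HCl (cat.), MeOH/THF, 40 °C
Reagents that add atoms: none
Why: Acid-catalysed acetal exchange removes the MOM group under conditions much milder than those needed to cleave benzyl or methyl aryl ethers, leaving 8-OH as the only free hydroxyl.

Step 14
Reactants: 22 5,7-bis(benzyloxy)-8-hydroxy-3,6-dimethoxy-2-(4-methoxyphenyl)-4H-chromen-4-one
Product: 23 5,7-bis(benzyloxy)-3,6-dimethoxy-2-(4-methoxyphenyl)-4-oxo-4H-chromen-8-yl 3-methylbutanoate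
Conditions: isovaleryl chloride, Et3N, DMAP (cat.), CH2Cl2, 0 °C → rt
Reagents that add atoms: 3-methylbutanoyl chloride CC(C)CC(Cl)=O
Why: DMAP-catalysed acylation of the single free phenol places the isovalerate on O-8 with no regiochemical choice.

Step 15
Reactants: 23 5,7-bis(benzyloxy)-3,6-dimethoxy-2-(4-methoxyphenyl)-4-oxo-4H-chromen-8-yl 3-methylbutanoate
Product: 24 5,7-dihydroxy-3,6-dimethoxy-2-(4-methoxyphenyl)-4-oxo-4H-chromen-8-yl 3-methylbutanoate (5,7,8-trihydroxy-3,6,4'-trimethoxyflavone 8-isovalerate)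
Conditions: H2 (1 atm), 10 % Pd/C, EtOAc/THF, rt; filter, evaporate without base
Reagents that add atoms: none
Why: Neutral catalytic hydrogenolysis cleaves both benzyl ethers without touching the aryl ester, the methyl ethers or the flavone core, and the base-free medium avoids 8→7 acyl migration.

**Compound list**
1 | 2-methoxybenzene-1,3-diol | COc1c(O)cccc1O | starting material
2 | 1,3-bis(benzyloxy)-2-methoxybenzene | COc1c(OCc2ccccc2)cccc1OCc1ccccc1 | intermediate
3 | [2,4-bis(benzyloxy)-3-methoxyphenyl]methylidene(dimethyl)iminium dichlorophosphate | C[N+](C)=Cc1ccc(OCc2ccccc2)c(OC)c1OCc1ccccc1.[O-]P(=O)(Cl)Cl | intermediate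
4 | 2,4-bis(benzyloxy)-3-methoxybenzaldehyde | O=Cc1ccc(OCc2ccccc2)c(OC)c1OCc1ccccc1 | intermediate
5 | 2,4-bis(benzyloxy)-3-methoxyphenyl formate | O=COc1ccc(OCc2ccccc2)c(OC)c1OCc1ccccc1 | intermediate
6 | 2,4-bis(benzyloxy)-3-methoxyphenol | Oc1ccc(OCc2ccccc2)c(OC)c1OCc1ccccc1 | intermediate
7 | 2,4-bis(benzyloxy)-6-(hydroxymethyl)-3-methoxyphenol | OCc1cc(OCc2ccccc2)c(OC)c(OCc2ccccc2)c1O | intermediate
8 | 3,5-bis(benzyloxy)-2-hydroxy-4-methoxybenzaldehyde | O=Cc1cc(OCc2ccccc2)c(OC)c(OCc2ccccc2)c1O | intermediate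
9 | 3,5-bis(benzyloxy)-4-methoxy-2-(methoxymethoxy)benzaldehyde | O=Cc1cc(OCc2ccccc2)c(OC)c(OCc2ccccc2)c1OCOC | intermediate
10 | 3,5-bis(benzyloxy)-4-methoxy-2-(methoxymethoxy)phenyl formate | O=COc1cc(OCc2ccccc2)c(OC)c(OCc2ccccc2)c1OCOC | intermediate
11 | 3,5-bis(benzyloxy)-4-methoxy-2-(methoxymethoxy)phenol | Oc1cc(OCc2ccccc2)c(OC)c(OCc2ccccc2)c1OCOC | intermediate
12 | 3,5-bis(benzyloxy)-2-(hydroxymethyl)-4-methoxy-6-(methoxymethoxy)phenol | OCc1c(O)c(OCOC)c(OCc2ccccc2)c(OC)c1OCc1ccccc1 | intermediate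
13 | 4,6-bis(benzyloxy)-2-hydroxy-5-methoxy-3-(methoxymethoxy)benzaldehyde | O=Cc1c(O)c(OCOC)c(OCc2ccccc2)c(OC)c1OCc1ccccc1 | intermediate
14 | racemic 1-[4,6-bis(benzyloxy)-2-hydroxy-5-methoxy-3-(methoxymethoxy)phenyl]ethan-1-ol | CC(O)c1c(O)c(OCOC)c(OCc2ccccc2)c(OC)c1OCc1ccccc1 | intermediate
15 | 1-[4,6-bis(benzyloxy)-2-hydroxy-5-methoxy-3-(methoxymethoxy)phenyl]ethan-1-one | CC(=O)c1c(O)c(OCOC)c(OCc2ccccc2)c(OC)c1OCc1ccccc1 | intermediate
16 | 4-methoxybenzaldehyde | COc1ccc(C=O)cc1 | starting material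
17 | racemic 1-[4,6-bis(benzyloxy)-2-hydroxy-5-methoxy-3-(methoxymethoxy)phenyl]-3-hydroxy-3-(4-methoxyphenyl)propan-1-one | COc1ccc(C(O)CC(=O)c2c(O)c(OCOC)c(OCc3ccccc3)c(OC)c2OCc2ccccc2)cc1 | intermediate
18 | (E)-1-[4,6-bis(benzyloxy)-2-hydroxy-5-methoxy-3-(methoxymethoxy)phenyl]-3-(4-methoxyphenyl)prop-2-en-1-one | COc1ccc(/C=C/C(=O)c2c(O)c(OCOC)c(OCc3ccccc3)c(OC)c2OCc2ccccc2)cc1 | intermediate
19 | racemic trans-5,7-bis(benzyloxy)-3-hydroxy-6-methoxy-8-(methoxymethoxy)-2-(4-methoxyphenyl)chroman-4-one (2R,3R enantiomer drawn) | O=C1[C@H](O)[C@@H](c2ccc(OC)cc2)Oc2c(OCOC)c(OCc3ccccc3)c(OC)c(OCc3ccccc3)c21 | intermediate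
20 | 5,7-bis(benzyloxy)-3-hydroxy-6-methoxy-8-(methoxymethoxy)-2-(4-methoxyphenyl)-4H-chromen-4-one | COc1ccc(-c2oc3c(OCOC)c(OCc4ccccc4)c(OC)c(OCc4ccccc4)c3c(=O)c2O)cc1 | intermediate
21 | 5,7-bis(benzyloxy)-3,6-dimethoxy-8-(methoxymethoxy)-2-(4-methoxyphenyl)-4H-chromen-4-one | COc1ccc(-c2oc3c(OCOC)c(OCc4ccccc4)c(OC)c(OCc4ccccc4)c3c(=O)c2OC)cc1 | intermediate
22 | 5,7-bis(benzyloxy)-8-hydroxy-3,6-dimethoxy-2-(4-methoxyphenyl)-4H-chromen-4-one | COc1ccc(-c2oc3c(O)c(OCc4ccccc4)c(OC)c(OCc4ccccc4)c3c(=O)c2OC)cc1 | intermediate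
23 | 5,7-bis(benzyloxy)-3,6-dimethoxy-2-(4-methoxyphenyl)-4-oxo-4H-chromen-8-yl 3-methylbutanoate | COc1ccc(-c2oc3c(OC(=O)CC(C)C)c(OCc4ccccc4)c(OC)c(OCc4ccccc4)c3c(=O)c2OC)cc1 | intermediate
24 | 5,7-dihydroxy-3,6-dimethoxy-2-(4-methoxyphenyl)-4-oxo-4H-chromen-8-yl 3-methylbutanoate | COc1ccc(-c2oc3c(OC(=O)CC(C)C)c(O)c(OC)c(O)c3c(=O)c2OC)cc1 | target

**Step count:** 15 steps in total. **Longest linear sequence:** 15 steps (1 → 24); 16 is used as bought.

**Three steps most likely to fail**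

Step 11 (Algar–Flynn–Oyamada). A 6'-alkoxy group on the chalcone can divert the reaction to the aurone. The fallback sets out from chalcone 18. Refluxing with NaOAc in EtOH closes it to racemic 5,7-bis(benzyloxy)-6-methoxy-8-(methoxymethoxy)-2-(4-methoxyphenyl)chroman-4-one F1. Dehydrogenation with I2 in pyridine at 90 °C (base-buffered, so the MOM group is safe) gives 5,7-bis(benzyloxy)-6-methoxy-8-(methoxymethoxy)-2-(4-methoxyphenyl)-4H-chromen-4-one F2. Epoxidation of C2=C3 with dimethyldioxirane (acetone/CH2Cl2, 0 °C) gives racemic 5,7-bis(benzyloxy)-2,3-epoxy-6-methoxy-8-(methoxymethoxy)-2-(4-methoxyphenyl)chroman-4-one F3, which opens on silica gel or with a trace of PPTS to flavonol 20, where the route is rejoined.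

Step 7 (second ortho-formylation, on the hindered, MOM-bearing, air-sensitive phenol). The fallback sets out from phenol 11 and replaces steps 7–9 by halogen–metal exchange. NBS (1 equiv, MeCN, –20 °C) brominates the only free ring position to give 3,5-bis(benzyloxy)-2-bromo-4-methoxy-6-(methoxymethoxy)phenol F4. n-BuLi (2.2 equiv, THF, –78 °C) deprotonates the phenol and exchanges bromine to give lithium 3,5-bis(benzyloxy)-2-lithio-4-methoxy-6-(methoxymethoxy)phenoxide F5. Acylation with N-methoxy-N-methylacetamide and an NH4Cl quench gives acetophenone 15, where the route is rejoined.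

Step 13 (MOM removal without loss of the acid-labile 5-O-benzyl group). If mixtures form, the fallback sets out from 21 and cleaves both groups on purpose. Conc. HCl/AcOH at 60 °C under N2 removes MOM and the peri 5-O-benzyl group, giving 7-(benzyloxy)-5,8-dihydroxy-3,6-dimethoxy-2-(4-methoxyphenyl)-4H-chromen-4-one F6. Isovaleryl chloride (1.05 equiv) with Et3N in CH2Cl2 at –20 °C acylates only the 8-OH, because the 5-OH is locked in a hydrogen bond to the C4 carbonyl, giving 7-(benzyloxy)-5-hydroxy-3,6-dimethoxy-2-(4-methoxyphenyl)-4-oxo-4H-chromen-8-yl 3-methylbutanoate F7. Hydrogenolysis (H2, Pd/C, EtOAc) of the one remaining benzyl ether comes back to the route at target 24.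

**Further compounds**
F1 | step 11 | racemic 5,7-bis(benzyloxy)-6-methoxy-8-(methoxymethoxy)-2-(4-methoxyphenyl)chroman-4-one | O=C1CC(c2ccc(OC)cc2)Oc2c(OCOC)c(OCc3ccccc3)c(OC)c(OCc3ccccc3)c21
F2 | step 11 | 5,7-bis(benzyloxy)-6-methoxy-8-(methoxymethoxy)-2-(4-methoxyphenyl)-4H-chromen-4-one | COc1ccc(-c2cc(=O)c3c(OCc4ccccc4)c(OC)c(OCc4ccccc4)c(OCOC)c3o2)cc1
F3 | step 11 | racemic 5,7-bis(benzyloxy)-2,3-epoxy-6-methoxy-8-(methoxymethoxy)-2-(4-methoxyphenyl)chroman-4-one | COc1ccc(C23OC2C(=O)c2c(OCc4ccccc4)c(OC)c(OCc4ccccc4)c(OCOC)c2O3)cc1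
F4 | step 7 | 3,5-bis(benzyloxy)-2-bromo-4-methoxy-6-(methoxymethoxy)phenol | Oc1c(Br)c(OCc2ccccc2)c(OC)c(OCc2ccccc2)c1OCOC
F5 | step 7 | lithium 3,5-bis(benzyloxy)-2-lithio-4-methoxy-6-(methoxymethoxy)phenoxide | [Li]Oc1c([Li])c(OCc2ccccc2)c(OC)c(OCc2ccccc2)c1OCOC
F6 | step 13 | 7-(benzyloxy)-5,8-dihydroxy-3,6-dimethoxy-2-(4-methoxyphenyl)-4H-chromen-4-one | COc1ccc(-c2oc3c(O)c(OCc4ccccc4)c(OC)c(O)c3c(=O)c2OC)cc1
F7 | step 13 | 7-(benzyloxy)-5-hydroxy-3,6-dimethoxy-2-(4-methoxyphenyl)-4-oxo-4H-chromen-8-yl 3-methylbutanoate | COc1ccc(-c2oc3c(OC(=O)CC(C)C)c(OCc4ccccc4)c(OC)c(O)c3c(=O)c2OC)cc1
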